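**Retrosynthetic overview**
1. 10 ⇒ 6 + 7. One acid-triggered cascade makes the C3–C3a bond, the lactone C–O bond and the exocyclic C=C. It copies the presumed biogenesis: an electron-rich dihydrochalcone captures the keto group of shikimate-derived phenylpyruvate, lactonises and loses water.
2. 6 ⇒ 4 + 5. C-acylation of C2v-symmetric 5-methoxypyrogallol leaves exactly one ring C–H free for the cascade.
3. 4 ⇒ 2 ⇒ 1. A Dakin oxidation installs the central OH, and selective 4-O-methylation of 2,4,6-trihydroxybenzaldehyde sets the lone OMe.
4. Ring order: all three benzene rings are bought. The only ring formed is the γ-lactone (benzofuran-2-one), in the last step, and no protecting groups are used.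

Assumption: the target has no stereocentre. Its only stereo-element is the exocyclic alkene, which the SMILES gives as Z (phenyl syn to the lactone C=O, anti to the 4-OMe side). "Single enantiomer" is therefore read as "single geometric isomer".

**Route**

Step 1
Reactants: 1 2,4,6-trihydroxybenzaldehyde
Product: 2 2,6-dihydroxy-4-methoxybenzaldehyde
Conditions: Me2SO4 (1.0 equiv), K2CO3 (1.0 equiv), acetone, reflux, 4 h
Reagents that add atoms: dimethyl sulfate, COS(=O)(=O)OC
Why: Williamson-type O-methylation in which the 4-OH (para to CHO, most acidic, not hydrogen-bonded to or crowded by the formyl group) is ionised first, so one equivalent of base and a hard electrophile methylate it selectively on oxygen; no stereocentre is involved.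

Step 2
Reactants: 2 2,6-dihydroxy-4-methoxybenzaldehyde
Product: 4 5-methoxybenzene-1,2,3-triol (5-methoxypyrogallol), via aryl formate 3 (not isolated)
Conditions: 30% aq H2O2 (1.1 equiv), B(OH)3, cat. H2SO4, THF, rt, Ar
Reagents that add atoms: hydrogen peroxide, OO
Why: Dakin oxidation in its acidic variant, where two ortho OH groups and a para OMe make aryl migration very fast, formate 3 hydrolyses in the wet acidic medium, and the absence of base keeps the air-sensitive triol un-ionised; no stereocentre is involved.

Step 3
Reactants: 4 5-methoxybenzene-1,2,3-triol; 5 3-phenylpropanoic acid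
Product: 6 1-(2,3,4-trihydroxy-6-methoxyphenyl)-3-phenylpropan-1-one (2′,3′,4′-trihydroxy-6′-methoxydihydrochalcone)
Conditions: 5 (1.1 equiv), BF3·OEt2 (as solvent), 85 °C, 2 h, Ar; aqueous work-up
Reagents that add atoms: none
Why: Friedel–Crafts (Nencki-type) C-acylation of a polyphenol with a free acid, in which the two open ring positions of 4 are symmetry-equivalent so only one regioisomer can form, and the chelated ketone shuts down a second acylation; no stereocentre is involved.

Step 4
Reactants: 6 1-(2,3,4-trihydroxy-6-methoxyphenyl)-3-phenylpropan-1-one; 7 phenylpyruvic acid (2-oxo-3-phenylpropanoic acid)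
Product: 10 (Z)-3-benzylidene-6,7-dihydroxy-4-methoxy-5-(3-phenylpropanoyl)benzofuran-2(3H)-one, via hydroxy acid 8 (not isolated), via 3-benzyl-3-hydroxylactone 9 (not isolated)
Conditions: 7 (2 equiv, added over 4 h), TfOH (20 mol %), HFIP, 55 °C, Ar, then 12 h at 55 °C
Reagents that add atoms: none
Why: Proposed new method: TfOH in strongly hydrogen-bonding HFIP activates the keto tautomer of 7, the only free ring carbon of 6 (C-5′, ortho to 4′-OH and 6′-OMe, para to 2′-OH) attacks it in a Friedel–Crafts hydroxyalkylation to give 8, the neighbouring 4′-OH (the 6′-oxygen is blocked as OMe) closes the five-membered lactone 9, and ionisation of the tertiary benzylic OH to a cation stabilised by 4-OMe and 6-OH followed by loss of a benzyl proton (E1) gives the conjugated benzylidene, whose geometry equilibrates through the same cation to Z because an E phenyl would clash with 4-OMe; the racemic centre of 8 and 9 is erased and no stereocentre remains; the closest known reaction type is the domino Friedel–Crafts/lactonisation of polyphenols with α-keto esters to 3-hydroxybenzofuran-2(3H)-ones, here extended to an enolisable α-keto acid and carried through dehydration.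

**Compound list**
1 | 2,4,6-trihydroxybenzaldehyde | O=Cc1c(O)cc(O)cc1O | starting material
2 | 2,6-dihydroxy-4-methoxybenzaldehyde | COc1cc(O)c(C=O)c(O)c1 | intermediate
3 | 2,6-dihydroxy-4-methoxyphenyl formate (not isolated) | COc1cc(O)c(OC=O)c(O)c1 | intermediate
4 | 5-methoxybenzene-1,2,3-triol (5-methoxypyrogallol) | COc1cc(O)c(O)c(O)c1 | intermediate
5 | 3-phenylpropanoic acid (hydrocinnamic acid) | OC(=O)CCc1ccccc1 | starting material
6 | 1-(2,3,4-trihydroxy-6-methoxyphenyl)-3-phenylpropan-1-one | COc1cc(O)c(O)c(O)c1C(=O)CCc1ccccc1 | intermediate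
7 | phenylpyruvic acid (2-oxo-3-phenylpropanoic acid) | OC(=O)C(=O)Cc1ccccc1 | starting material
8 | 2-hydroxy-3-phenyl-2-[2,3,4-trihydroxy-6-methoxy-5-(3-phenylpropanoyl)phenyl]propanoic acid (racemic, not isolated) | COc1c(C(=O)CCc2ccccc2)c(O)c(O)c(O)c1C(O)(Cc1ccccc1)C(=O)O | intermediate
9 | 3-benzyl-3,6,7-trihydroxy-4-methoxy-5-(3-phenylpropanoyl)benzofuran-2(3H)-one (racemic, not isolated) | COc1c(C(=O)CCc2ccccc2)c(O)c(O)c2OC(=O)C(O)(Cc3ccccc3)c12 | intermediate
10 | (Z)-3-benzylidene-6,7-dihydroxy-4-methoxy-5-(3-phenylpropanoyl)benzofuran-2(3H)-one | COc1c(C(=O)CCc2ccccc2)c(O)c(O)c2c1/C(=C/c1ccccc1)C(=O)O2 | target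

Total step count: 4. Longest linear sequence: 4 (1 → 2 → 4 → 6 → 10).

**Steps most likely to fail, with fallbacks**

Step 4 carries the most risk. Acid 7 can self-condense, the acyl-deactivated ring may attack a ketone only slowly, and the cation from 9 could be trapped by a second molecule of 6.
- The fallback sets out from 6 and comes back at 10. It builds the lactone from an aldehyde-level C2 unit and makes the alkene afterwards by condensation.
- Compound 6 is heated with 50% aq glyoxylic acid and cat. p-TsOH in 1,2-dichloroethane under a water separator. This gives 2-hydroxy-2-[2,3,4-trihydroxy-6-methoxy-5-(3-phenylpropanoyl)phenyl]acetic acid F1.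
- That acid closes in the flask to 3,6,7-trihydroxy-4-methoxy-5-(3-phenylpropanoyl)benzofuran-2(3H)-one F2.
- SnCl2 with conc. HCl in AcOH removes the benzylic OH, as in the reduction of electron-rich mandelic acids to arylacetic acids, and does not touch the aryl ketone. The product is 6,7-dihydroxy-4-methoxy-5-(3-phenylpropanoyl)benzofuran-2(3H)-one F3.
- Knoevenagel condensation of this acidic lactone with benzaldehyde (piperidinium acetate, toluene, reflux, Ar) gives 10, Z for the same steric reason.

Step 1 is second, because methylation may run on to the 4,6-dimethyl ether or occur on carbon.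
- The fallback sets out from 1 and comes back at 2. Every OH is methylated, and the two ortho methyl groups are then removed under chelation control.
- Excess Me2SO4/K2CO3 gives 2,4,6-trimethoxybenzaldehyde F4, which is also a cheap catalogue compound.
- AlCl3 (4 equiv) in CH2Cl2 at reflux is held by the formyl oxygen and cleaves one ortho OMe to give 2-hydroxy-4,6-dimethoxybenzaldehyde F5. It then cleaves the other ortho OMe to give 2.
- The 4-OMe cannot chelate and stays.

Step 2 is third, because 4 is very electron-rich. It can be over-oxidised to hydroxyquinones and lost on isolation.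
- The fallback sets out from 2 (with 5) and comes back at 6, bypassing 4 by swapping the order of oxidation and acylation.
- Compounds 2 and 5 in BF3·OEt2 at 70 °C give 2,6-dihydroxy-4-methoxy-3-(3-phenylpropanoyl)benzaldehyde F6. The two open positions of 2 are equivalent, and the reaction parallels the known second acylation of monoacylphloroglucinols.
- The same Dakin conditions then convert only the aldehyde, through 2,6-dihydroxy-4-methoxy-3-(3-phenylpropanoyl)phenyl formate F7, into the new OH of 6. The ketone of 6 makes it far less oxidisable than 4.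

**Further compounds**
F1 | step 4 | 2-hydroxy-2-[2,3,4-trihydroxy-6-methoxy-5-(3-phenylpropanoyl)phenyl]acetic acid (racemic) | COc1c(C(=O)CCc2ccccc2)c(O)c(O)c(O)c1C(O)C(=O)O
F2 | step 4 | 3,6,7-trihydroxy-4-methoxy-5-(3-phenylpropanoyl)benzofuran-2(3H)-one (racemic) | COc1c(C(=O)CCc2ccccc2)c(O)c(O)c2OC(=O)C(O)c12
F3 | step 4 | 6,7-dihydroxy-4-methoxy-5-(3-phenylpropanoyl)benzofuran-2(3H)-one | COc1c(C(=O)CCc2ccccc2)c(O)c(O)c2OC(=O)Cc12
F4 | step 1 | 2,4,6-trimethoxybenzaldehyde | COc1cc(OC)c(C=O)c(OC)c1
F5 | step 1 | 2-hydroxy-4,6-dimethoxybenzaldehyde | COc1cc(O)c(C=O)c(OC)c1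
F6 | step 2 | 2,6-dihydroxy-4-methoxy-3-(3-phenylpropanoyl)benzaldehyde | COc1cc(O)c(C=O)c(O)c1C(=O)CCc1ccccc1
F7 | step 2 | 2,6-dihydroxy-4-methoxy-3-(3-phenylpropanoyl)phenyl formate | COc1cc(O)c(OC=O)c(O)c1C(=O)CCc1ccccc1
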